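## Retrosynthetic overview

1. The last bonds made or broken are the four O–CH3 bonds (BBr3) and the pyrrole N–CH2 bond. Cutting these splits the target into 3,4-bis(7,8-dimethoxyquinolin-5-yl)-1H-pyrrole and (3S)-1-(3-chloropropyl)-3-methylazecane.
2. Feature used: the ten azecane atoms N1 and C2–C10 are the perimeter N1–C2–C3–C4–C4a–C5–C6–C7–C8–C8a of a 1,2,3,4,5,6,7,8-octahydroquinoline. Only the fusion bond C4a=C8a (azecane C5 to C10) is extra. That bond is an enamine double bond, and the methyl-bearing C3 is the same atom in both ring systems.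
3. The ten-membered ring is therefore never cyclised. Ozone cuts C4a=C8a to the azecane-2,7-dione (lactam C=O at former C8a, ketone at former C4a), and both carbonyl groups are then erased by tosylhydrazone reduction and LiAlH4.
4. The bicyclic enamine comes from cyclohexanone, alkylated as its dimethylhydrazone with an N-Boc γ-amino iodide. The iodide is built from (2S)-3-bromo-2-methylpropan-1-ol (source of C3) and O-silylated 3-aminopropanol, and freeing the nitrogen closes the six-membered N ring by condensation.
5. Ring order, azecane branch: cyclohexane (bought), then the tetrahydropyridine ring, then the ten-membered ring by fusion-bond scission. Aryl branch: the quinoline pyridine ring (Skraup), then a bought pyrrole diarylated by double Suzuki coupling.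

Key step: step 8

Assumption: (2S)-3-bromo-2-methylpropan-1-ol (the Roche-ester skeleton at the alcohol oxidation level) is taken as the commercial chiral C4 unit. The spectator side-chain hydroxyl is carried as its TBDPS ether because it must outlast TFA, and the target is isolated as the neutral free base under argon.

## Route

Step 1
Reactants: 1 3-aminopropan-1-ol
Product: 2 3-[(tert-butyldiphenylsilyl)oxy]propan-1-amine
Conditions: TBDPSCl (1.0 equiv), imidazole, CH2Cl2, 0 °C → rt
Reagents that add atoms: tert-butyl(chloro)diphenylsilane (TBDPSCl), CC(C)(C)[Si](Cl)(c1ccccc1)c1ccccc1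
Why: Chemoselective O-silylation of an amino alcohol: the Si–O bond is the thermodynamic sink and any N-silyl species is hydrolysed on aqueous work-up, and TBDPS is chosen because it should outlast TFA, azaenolate base, ozone and hydride later in the route.

Step 2
Reactants: 2 3-[(tert-butyldiphenylsilyl)oxy]propan-1-amine (2.5 equiv); 3 (2S)-3-bromo-2-methylpropan-1-ol
Product: 5 tert-butyl N-{3-[(tert-butyldiphenylsilyl)oxy]propyl}-N-[(2R)-3-hydroxy-2-methylpropyl]carbamate, via secondary amine 4 (not isolated)
Conditions: K2CO3, NaI (10 mol %), MeCN, 75 °C; then Boc2O, rt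
Reagents that add atoms: di-tert-butyl dicarbonate (Boc2O), CC(C)(C)OC(=O)OC(=O)OC(C)(C)C
Why: Iodide-catalysed SN2 N-alkylation at the primary C–Br carbon followed by carbamate formation in the same flask: the stereocentre sits one carbon away from the reacting centre and is untouched (the descriptor changes from S to R only because CH2OH now outranks CH2N), excess amine plus the β-branch hold back double alkylation, the alcohol oxidation level excludes the elimination and conjugate re-addition that would racemise a β-leaving-group ester, and the Boc group prevents azetidine formation once the iodide is in place.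

Step 3
Reactants: 5 tert-butyl N-{3-[(tert-butyldiphenylsilyl)oxy]propyl}-N-[(2R)-3-hydroxy-2-methylpropyl]carbamate
Product: 6 tert-butyl N-{3-[(tert-butyldiphenylsilyl)oxy]propyl}-N-[(2R)-3-iodo-2-methylpropyl]carbamate
Conditions: I2, PPh3, imidazole, CH2Cl2, 0 °C → rt
Reagents that add atoms: iodine, II
Why: Appel-type iodination via the alkoxyphosphonium salt with SN2 displacement at the primary carbinol carbon, under near-neutral conditions that leave Boc, TBDPS and the adjacent stereocentre alone.

Step 4
Reactants: 7 cyclohexanone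
Product: 8 cyclohexanone N,N-dimethylhydrazone
Conditions: Me2NNH2 (1.5 equiv), AcOH (cat.), EtOH, reflux
Reagents that add atoms: 1,1-dimethylhydrazine, CN(C)N
Why: Acid-catalysed carbonyl condensation to the hydrazone, which turns the ketone into a substrate that can be metalated cleanly and monoalkylated.

Step 5
Reactants: 8 cyclohexanone N,N-dimethylhydrazone (1.3 equiv); 6 tert-butyl N-{3-[(tert-butyldiphenylsilyl)oxy]propyl}-N-[(2R)-3-iodo-2-methylpropyl]carbamate
Product: 10 tert-butyl N-{3-[(tert-butyldiphenylsilyl)oxy]propyl}-N-{(2S)-3-[2-(2,2-dimethylhydrazinylidene)cyclohexyl]-2-methylpropyl}carbamate (epimers at the ring carbon), via lithium azaenolate 9 (not isolated)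
Conditions: LiN(iPr)2 (LDA), THF, 0 °C; then 6, −78 °C → rt
Reagents that add atoms: none
Why: Alkylation of a metalated N,N-dimethylhydrazone: the strongly nucleophilic lithium azaenolate 9 displaces iodide from the β-branched primary carbon in an SN2 step without the proton transfer and polyalkylation that plague the free ketone enolate, the tertiary carbamate has no acidic N–H, and the new ring stereocentre (formed as an epimer mixture) becomes sp2 again in step 7.

Step 6
Reactants: 10 alkylated dimethylhydrazone
Product: 11 tert-butyl N-{3-[(tert-butyldiphenylsilyl)oxy]propyl}-N-[(2S)-2-methyl-3-(2-oxocyclohexyl)propyl]carbamate (epimers at the ring carbon)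
Conditions: sat. aq. (CO2H)2, Et2O, rt
Reagents that add atoms: water, O
Why: Biphasic acid hydrolysis of the hydrazone, pulled forward by extraction of the protonated hydrazine into water, at an acidity too low to touch Boc or TBDPS.

Step 7
Reactants: 11 N-Boc amino ketone
Product: 13 (3S)-1-{3-[(tert-butyldiphenylsilyl)oxy]propyl}-3-methyl-1,2,3,4,5,6,7,8-octahydroquinoline, via amino ketone TFA salt 12 (not isolated)
Conditions: TFA, CH2Cl2, 0 °C → rt; 2 M aq. NaOH, Et2O, 0 °C; 4 Å MS, toluene, rt → 60 °C, Ar (used directly)
Reagents that add atoms: none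
Why: Acidolytic Boc cleavage gives ammonium salt 12, and on basification the free secondary amine adds to the ketone (6-exo-trig) and loses water in an intramolecular enamine condensation; the double bond should settle at C4a=C8a, tetrasubstituted and endocyclic to both rings, because tying nitrogen and C4 into one ring removes the allylic strain that disfavours acyclic tetrasubstituted enamines, and C3 is remote from every ionising position.

Step 8
Reactants: 13 (3S)-1-{3-[(tert-butyldiphenylsilyl)oxy]propyl}-3-methyl-1,2,3,4,5,6,7,8-octahydroquinoline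
Product: 17 (9S)-1-{3-[(tert-butyldiphenylsilyl)oxy]propyl}-9-methylazecane-2,7-dione, via primary ozonide 14 (not isolated), via carbonyl oxide 15 (not isolated), via methoxy hydroperoxide 16 (not isolated)
Conditions: O3/O2, dry CH2Cl2–MeOH (5:1), Sudan Red 7B end point, −78 °C; Ar purge; Me2S, −78 °C → rt
Reagents that add atoms: ozone, [O-][O+]=O
Why: Ozone adds to the most electron-rich π bond of 13, the nitrogen-pushed C4a=C8a bond, starting at the β-carbon C4a and collapsing to primary ozonide 14; Criegee cycloreversion leaves the lactam carbonyl at nitrogen-bearing C8a and carbonyl oxide 15 at C4a, methanol traps 15 as methoxy hydroperoxide 16, and Me2S reduces 16 to the ketone. The closest known reaction types are the ozonolytic or photooxygenative cleavage of enamines to amide plus ketone, the Witkop–Winterfeldt scission of the C2=C3 bond of ring-fused indoles to medium-ring keto lactams, and the cleavage of ring-fusion enol ethers to ten-membered keto lactones. The ten-membered ring is not closed by any cyclisation mode: its ten atoms are already linked around the bicycle and the ring appears by scission of the zero-atom bridge, so no entropic or transannular price is paid in a bond-forming transition state. No stereocentre is created; C3 of 13 becomes C9 of 17, β to the ketone and two carbons from nitrogen, where it can neither enolise nor take part in an elimination. The step needs chemoselectivity for the enamine over the phenyl rings, the silyl ether and nitrogen, secured by the very large rate gap at −78 °C with dye end-point control and by nitrogen ending as a non-basic amide, and it needs positional purity of the double bond, secured by the thermodynamic preference established in step 7.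

Step 9
Reactants: 17 (9S)-1-{3-[(tert-butyldiphenylsilyl)oxy]propyl}-9-methylazecane-2,7-dione
Product: 18 N'-[(9S)-1-{3-[(tert-butyldiphenylsilyl)oxy]propyl}-9-methyl-2-oxoazecan-7-ylidene]-4-methylbenzenesulfonohydrazide (E/Z mixture)
Conditions: TsNHNH2 (1.2 equiv), MeOH, 50 °C
Reagents that add atoms: 4-methylbenzenesulfonohydrazide (TsNHNH2), Cc1ccc(cc1)S(=O)(=O)NN
Why: Condensation of the only electrophilic carbonyl, the C7 ketone, with tosylhydrazide (first half of a Caglioti deoxygenation); the tertiary lactam does not react and no stereocentre is α to the new C=N bond.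

Step 10
Reactants: 18 tosylhydrazone
Product: 20 (9S)-1-{3-[(tert-butyldiphenylsilyl)oxy]propyl}-9-methylazecan-2-one, via alkyl diazene 19 (not isolated)
Conditions: catecholborane, CHCl3, −10 °C → rt; then NaOAc·3H2O, reflux
Reagents that add atoms: none
Why: Caglioti-type tosylhydrazone reduction in its catecholborane variant: B–H adds across C=N, acetate releases sulfinate to give diazene 19, which loses N2 with hydrogen delivery to C7, all under non-basic conditions that avoid diazoalkane and carbene chemistry and leave lactam and silyl ether intact; the ketone is removed before the lactam because a ten-membered amino ketone would lock up in a transannular N to C=O interaction.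

Step 11
Reactants: 20 (9S)-1-{3-[(tert-butyldiphenylsilyl)oxy]propyl}-9-methylazecan-2-one
Product: 21 (3S)-1-{3-[(tert-butyldiphenylsilyl)oxy]propyl}-3-methylazecane
Conditions: LiAlH4, THF, reflux; H2O, 15 % aq. NaOH, H2O
Reagents that add atoms: none
Why: Hydride reduction of a tertiary lactam to the cyclic amine through the aluminate hemiaminal and the iminium ion; should hydride also attack the silyl ether near the new amine, this only anticipates step 12.

Step 12
Reactants: 21 (3S)-1-{3-[(tert-butyldiphenylsilyl)oxy]propyl}-3-methylazecane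
Product: 22 3-[(3S)-3-methylazecan-1-yl]propan-1-ol
Conditions: TBAF, THF, rt
Reagents that add atoms: none
Why: Fluoride-mediated desilylation driven by the strength of the Si–F bond, with nothing else in the molecule susceptible to fluoride.

Step 13
Reactants: 22 3-[(3S)-3-methylazecan-1-yl]propan-1-ol
Product: 23 (3S)-1-(3-chloropropyl)-3-methylazecane hydrochloride
Conditions: SOCl2, CH2Cl2, 0 °C → reflux
Reagents that add atoms: thionyl chloride, O=S(Cl)Cl
Why: Deoxychlorination through the chlorosulfite ester with SN2 attack of chloride; the HCl formed protonates the ring nitrogen, which blocks intramolecular quaternisation and gives a storable salt.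

Step 14
Reactants: 24 2,3-dimethoxyaniline; 25 glycerol
Product: 28 7,8-dimethoxyquinoline, via acrolein 26 (not isolated), via 7,8-dimethoxy-1,2-dihydroquinoline 27 (not isolated)
Conditions: conc. H2SO4, 3-O2NC6H4SO3Na, FeSO4 (cat.), 130–140 °C; then aq. NaOH
Reagents that add atoms: none
Why: Skraup quinoline synthesis: glycerol dehydrates to acrolein 26, the aniline adds in aza-Michael fashion, Friedel–Crafts-type cyclodehydration takes place at the only free ortho position and the nitroarene dehydrogenates 27, so the 7,8-dimethoxy pattern is the only possible regiochemical outcome.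

Step 15
Reactants: 28 7,8-dimethoxyquinoline
Product: 29 5-bromo-7,8-dimethoxyquinoline
Conditions: NBS (1.05 equiv), MeCN, 0 °C → rt
Reagents that add atoms: N-bromosuccinimide, O=C1CCC(=O)N1Br
Why: Electrophilic aromatic bromination of the electron-rich carbocyclic ring: C5 is para to the C8 methoxy group and an α-position of the fused arene, the same preference that sends bromine to C4 of 1,2-dimethoxynaphthalene, while the pyridine ring is deactivated.

Step 16
Reactants: 29 5-bromo-7,8-dimethoxyquinoline
Product: 30 7,8-dimethoxy-5-(4,4,5,5-tetramethyl-1,3,2-dioxaborolan-2-yl)quinoline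
Conditions: B2pin2, PdCl2(dppf) (3 mol %), KOAc, 1,4-dioxane, 90 °C
Reagents that add atoms: bis(pinacolato)diboron, CC1(C)OB(OC1(C)C)B1OC(C)(C)C(C)(C)O1
Why: Miyaura borylation: oxidative addition of zerovalent palladium to the C–Br bond, acetate-assisted transmetalation from B2pin2 and reductive elimination, with a base too weak to trigger homocoupling.

Step 17
Reactants: 31 1-(triisopropylsilyl)-1H-pyrrole
Product: 32 3,4-dibromo-1-(triisopropylsilyl)-1H-pyrrole
Conditions: NBS (2.0 equiv), THF, −78 °C → rt
Reagents that add atoms: N-bromosuccinimide, O=C1CCC(=O)N1Br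
Why: Twofold electrophilic bromination in which the bulky N-triisopropylsilyl group shields C2 and C5, so that both bromine atoms should enter the β-positions C3 and C4.

Step 18
Reactants: 32 3,4-dibromo-1-(triisopropylsilyl)-1H-pyrrole; 30 7,8-dimethoxy-5-(4,4,5,5-tetramethyl-1,3,2-dioxaborolan-2-yl)quinoline (2.5 equiv)
Product: 34 3,4-bis(7,8-dimethoxyquinolin-5-yl)-1-(triisopropylsilyl)-1H-pyrrole, via monoarylated bromopyrrole 33 (not isolated)
Conditions: Pd(OAc)2 (5 mol %), SPhos (10 mol %), K3PO4, toluene–H2O (10:1), 90 °C
Reagents that add atoms: none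
Why: Double Suzuki–Miyaura coupling through monoarylated 33; the bulky electron-rich biarylphosphine speeds oxidative addition into the electron-rich bromopyrrole and reductive elimination next to the first peri-hindered quinolinyl group, and the silyl group keeps the pyrrole nitrogen off the metal.

Step 19
Reactants: 34 3,4-bis(7,8-dimethoxyquinolin-5-yl)-1-(triisopropylsilyl)-1H-pyrrole
Product: 35 3,4-bis(7,8-dimethoxyquinolin-5-yl)-1H-pyrrole
Conditions: TBAF, THF, 0 °C → rt
Reagents that add atoms: none
Why: Fluoride cleavage of the labile N–Si bond; the methyl ethers and the biaryl bonds are inert.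

Step 20
Reactants: 35 3,4-bis(7,8-dimethoxyquinolin-5-yl)-1H-pyrrole; 23 (3S)-1-(3-chloropropyl)-3-methylazecane hydrochloride
Product: 37 5,5'-(1-{3-[(3S)-3-methylazecan-1-yl]propyl}-1H-pyrrole-3,4-diyl)bis(7,8-dimethoxyquinoline), via sodium pyrrolide 36 (not isolated)
Conditions: NaH (3.5 equiv), DMF, 0 °C; then 23, NaI (10 mol %), 60 °C
Reagents that add atoms: none
Why: SN2 N-alkylation of sodium pyrrolide 36 in a dipolar aprotic solvent with iodide catalysis: the ionic sodium salt reacts at nitrogen rather than carbon, the quinoline nitrogens are far weaker nucleophiles, extra NaH frees the amine of 23, and even if that free base closes to a spiro-azetidinium ion its ring opening by 36 leads to the same product.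

Step 21
Reactants: 37 5,5'-(1-{3-[(3S)-3-methylazecan-1-yl]propyl}-1H-pyrrole-3,4-diyl)bis(7,8-dimethoxyquinoline)
Product: 38 5,5'-(1-{3-[(3S)-3-methylazecan-1-yl]propyl}-1H-pyrrole-3,4-diyl)bis(quinoline-7,8-diol) (CNP0141397.1)
Conditions: BBr3 (14 equiv), CH2Cl2, −78 °C → rt; MeOH, 0 °C, evaporate (repeat); degassed aq. NaHCO3 to pH 7, Ar
Reagents that add atoms: none
Why: Lewis-acid cleavage of aryl methyl ethers: BBr3 coordinates each ether oxygen and bromide removes methyl by SN2, the excess covers the three basic nitrogens, methanolysis strips boron from the catecholates as B(OMe)3, exclusion of air during neutralisation protects the catechols, and the C–N bonds and the stereocentre are not affected.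

## Compound list

1 | 3-aminopropan-1-ol | NCCCO | starting material
2 | 3-[(tert-butyldiphenylsilyl)oxy]propan-1-amine | NCCCO[Si](c1ccccc1)(c1ccccc1)C(C)(C)C | intermediate
3 | (2S)-3-bromo-2-methylpropan-1-ol | C[C@H](CBr)CO | starting material
4 | (2R)-3-({3-[(tert-butyldiphenylsilyl)oxy]propyl}amino)-2-methylpropan-1-ol | C[C@H](CNCCCO[Si](c1ccccc1)(c1ccccc1)C(C)(C)C)CO | intermediate
5 | tert-butyl N-{3-[(tert-butyldiphenylsilyl)oxy]propyl}-N-[(2R)-3-hydroxy-2-methylpropyl]carbamate | C[C@H](CN(CCCO[Si](c1ccccc1)(c1ccccc1)C(C)(C)C)C(=O)OC(C)(C)C)CO | intermediate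
6 | tert-butyl N-{3-[(tert-butyldiphenylsilyl)oxy]propyl}-N-[(2R)-3-iodo-2-methylpropyl]carbamate | C[C@H](CN(CCCO[Si](c1ccccc1)(c1ccccc1)C(C)(C)C)C(=O)OC(C)(C)C)CI | intermediate
7 | cyclohexanone | O=C1CCCCC1 | starting material
8 | cyclohexanone N,N-dimethylhydrazone | CN(C)N=C1CCCCC1 | intermediate
9 | lithium azaenolate of 8 | CN(C)N([Li])C1=CCCCC1 | intermediate
10 | tert-butyl N-{3-[(tert-butyldiphenylsilyl)oxy]propyl}-N-{(2S)-3-[2-(2,2-dimethylhydrazinylidene)cyclohexyl]-2-methylpropyl}carbamate (ring carbon unspecified) | C[C@H](CN(CCCO[Si](c1ccccc1)(c1ccccc1)C(C)(C)C)C(=O)OC(C)(C)C)CC1CCCCC1=NN(C)C | intermediate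
11 | tert-butyl N-{3-[(tert-butyldiphenylsilyl)oxy]propyl}-N-[(2S)-2-methyl-3-(2-oxocyclohexyl)propyl]carbamate (ring carbon unspecified) | C[C@H](CN(CCCO[Si](c1ccccc1)(c1ccccc1)C(C)(C)C)C(=O)OC(C)(C)C)CC1CCCCC1=O | intermediate
12 | 2-[(2S)-3-({3-[(tert-butyldiphenylsilyl)oxy]propyl}amino)-2-methylpropyl]cyclohexanone trifluoroacetate salt | C[C@H](CNCCCO[Si](c1ccccc1)(c1ccccc1)C(C)(C)C)CC1CCCCC1=O.OC(=O)C(F)(F)F | intermediate
13 | (3S)-1-{3-[(tert-butyldiphenylsilyl)oxy]propyl}-3-methyl-1,2,3,4,5,6,7,8-octahydroquinoline | C[C@@H]1CN(CCCO[Si](c2ccccc2)(c2ccccc2)C(C)(C)C)C2=C(CCCC2)C1 | intermediate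
14 | primary ozonide of 13 (4a,8a-epitrioxy-decahydroquinoline, 3S, fusion carbons unspecified) | C[C@@H]1CN(CCCO[Si](c2ccccc2)(c2ccccc2)C(C)(C)C)C23CCCCC2(C1)OOO3 | intermediate
15 | (9S)-lactam carbonyl oxide (C7 carbonyl O-oxide of 17) | C[C@H]1CC(=[O+][O-])CCCCC(=O)N(CCCO[Si](c2ccccc2)(c2ccccc2)C(C)(C)C)C1 | intermediate
16 | (9S)-1-{3-[(tert-butyldiphenylsilyl)oxy]propyl}-7-hydroperoxy-7-methoxy-9-methylazecan-2-one (C7 unspecified) | C[C@H]1CC(OC)(OO)CCCCC(=O)N(CCCO[Si](c2ccccc2)(c2ccccc2)C(C)(C)C)C1 | intermediate
17 | (9S)-1-{3-[(tert-butyldiphenylsilyl)oxy]propyl}-9-methylazecane-2,7-dione | C[C@H]1CC(=O)CCCCC(=O)N(CCCO[Si](c2ccccc2)(c2ccccc2)C(C)(C)C)C1 | intermediate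
18 | N'-[(9S)-1-{3-[(tert-butyldiphenylsilyl)oxy]propyl}-9-methyl-2-oxoazecan-7-ylidene]-4-methylbenzenesulfonohydrazide | C[C@H]1CC(=NNS(=O)(=O)c2ccc(C)cc2)CCCCC(=O)N(CCCO[Si](c2ccccc2)(c2ccccc2)C(C)(C)C)C1 | intermediate
19 | (9S)-1-{3-[(tert-butyldiphenylsilyl)oxy]propyl}-7-diazenyl-9-methylazecan-2-one (C7 unspecified) | C[C@H]1CC(N=N)CCCCC(=O)N(CCCO[Si](c2ccccc2)(c2ccccc2)C(C)(C)C)C1 | intermediate
20 | (9S)-1-{3-[(tert-butyldiphenylsilyl)oxy]propyl}-9-methylazecan-2-one | C[C@H]1CCCCCCC(=O)N(CCCO[Si](c2ccccc2)(c2ccccc2)C(C)(C)C)C1 | intermediate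
21 | (3S)-1-{3-[(tert-butyldiphenylsilyl)oxy]propyl}-3-methylazecane | C[C@H]1CCCCCCCN(CCCO[Si](c2ccccc2)(c2ccccc2)C(C)(C)C)C1 | intermediate
22 | 3-[(3S)-3-methylazecan-1-yl]propan-1-ol | C[C@H]1CCCCCCCN(CCCO)C1 | intermediate
23 | (3S)-1-(3-chloropropyl)-3-methylazecane hydrochloride | C[C@H]1CCCCCCCN(CCCCl)C1.Cl | intermediate
24 | 2,3-dimethoxyaniline | COc1cccc(N)c1OC | starting material
25 | glycerol | OCC(O)CO | starting material
26 | acrolein | C=CC=O | intermediate
27 | 7,8-dimethoxy-1,2-dihydroquinoline | COc1ccc2C=CCNc2c1OC | intermediate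
28 | 7,8-dimethoxyquinoline | COc1ccc2cccnc2c1OC | intermediate
29 | 5-bromo-7,8-dimethoxyquinoline | COc1cc(Br)c2cccnc2c1OC | intermediate
30 | 7,8-dimethoxy-5-(4,4,5,5-tetramethyl-1,3,2-dioxaborolan-2-yl)quinoline | COc1cc(B2OC(C)(C)C(C)(C)O2)c2cccnc2c1OC | intermediate
31 | 1-(triisopropylsilyl)-1H-pyrrole | CC(C)[Si](C(C)C)(C(C)C)n1cccc1 | starting material
32 | 3,4-dibromo-1-(triisopropylsilyl)-1H-pyrrole | CC(C)[Si](C(C)C)(C(C)C)n1cc(Br)c(Br)c1 | intermediate
33 | 5-[4-bromo-1-(triisopropylsilyl)-1H-pyrrol-3-yl]-7,8-dimethoxyquinoline | CC(C)[Si](C(C)C)(C(C)C)n1cc(Br)c(-c2cc(OC)c(OC)c3ncccc23)c1 | intermediate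
34 | 3,4-bis(7,8-dimethoxyquinolin-5-yl)-1-(triisopropylsilyl)-1H-pyrrole | CC(C)[Si](C(C)C)(C(C)C)n1cc(-c2cc(OC)c(OC)c3ncccc23)c(-c2cc(OC)c(OC)c3ncccc23)c1 | intermediate
35 | 3,4-bis(7,8-dimethoxyquinolin-5-yl)-1H-pyrrole | COc1cc(-c2c[nH]cc2-c2cc(OC)c(OC)c3ncccc23)c2cccnc2c1OC | intermediate
36 | sodium 3,4-bis(7,8-dimethoxyquinolin-5-yl)pyrrol-1-ide | [Na+].COc1cc(-c2c[n-]cc2-c2cc(OC)c(OC)c3ncccc23)c2cccnc2c1OC | intermediate
37 | 5,5'-(1-{3-[(3S)-3-methylazecan-1-yl]propyl}-1H-pyrrole-3,4-diyl)bis(7,8-dimethoxyquinoline) | C[C@H]1CCCCCCCN(CCCn2cc(-c3cc(OC)c(OC)c4ncccc34)c(-c3cc(OC)c(OC)c4ncccc34)c2)C1 | intermediate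
38 | 5,5'-(1-{3-[(3S)-3-methylazecan-1-yl]propyl}-1H-pyrrole-3,4-diyl)bis(quinoline-7,8-diol) (CNP0141397.1) | C[C@H]1CCCCCCCN(CCCn2cc(-c3cc(O)c(O)c4ncccc34)c(-c3cc(O)c(O)c4ncccc34)c2)C1 | target

## Step count and risks

Total step count: 21.
Longest linear sequence: 14 steps (steps 1, 2, 3, 5, 6, 7, 8, 9, 10, 11, 12, 13, 20, 21).

**Steps most likely to fail**

**1. Step 8 (key step).**
- The zwitterion formed when ozone attacks C4a may shed O2 and pass on a single oxygen atom, so that C4a is hydroxylated instead of the fusion bond being cut.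
- Traces of water may reopen the enamine to the amino ketone, whose free secondary amine is then oxidised.
- Any material whose double bond has slipped to C8=C8a is cut at the wrong bond.
- Fallback: the fallback sets out from 13. The dipolar cycloaddition and Criegee sequence is replaced by a [2+2] photooxygenation (O2, tetraphenylporphyrin, visible light, CH2Cl2, −78 °C). This should give the 4a,8a-epidioxide (1,2-dioxetane) F1. Neither dioxetane carbon carries hydrogen, so on warming to room temperature only C–C cycloreversion is open to it. This delivers the amide and the ketone at once, without a carbonyl oxide, a reductant or any chance of single-oxygen transfer. The route is rejoined at 17.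

**2. Step 18.**
- The second coupling may stall because of crowding between two peri-substituted aryl groups on neighbouring pyrrole carbons.
- The electron-rich heteroaryl boronate may protodeboronate.
- Aqueous base may strip the N-silyl group early, and the resulting pyrrolide binds palladium.
- Fallback: the fallback sets out from 29 and builds the pyrrole ring around a preformed aryl–C–C–aryl unit instead of arylating a pyrrole. Double Stille coupling with (E)-1,2-bis(tributylstannyl)ethene (Pd(PPh3)4, toluene, 100 °C) should give (E)-1,2-bis(7,8-dimethoxyquinolin-5-yl)ethene F2. A van Leusen pyrrole synthesis (TosMIC, NaOtBu, DMSO, rt) then adds the C–N–C unit across the alkene with loss of sulfinate. The route is rejoined at 35, and compounds 30 to 34 are bypassed.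

**3. Step 10.**
- Hydroboration of the medium-ring C=N bond may be slow.
- Elimination to ring alkenes or transannular hydrogen shifts may compete during loss of nitrogen.
- Prolonged exposure to the borane may start to reduce the lactam.
- Fallback: the fallback sets out from 17 and skips 18. Thioketalisation with ethane-1,2-dithiol and BF3·OEt2 in CH2Cl2 should give the spiro-1,3-dithiolane (7S)-9-{3-[(tert-butyldiphenylsilyl)oxy]propyl}-7-methyl-1,4-dithia-9-azaspiro[4.9]tetradecan-10-one F3. Raney Ni in EtOH (Mozingo reduction) then replaces both C–S bonds by C–H without any nitrogen-extrusion intermediate. The route is rejoined at 20.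

## Further compounds

F1 | step 8 | (3S)-1-{3-[(tert-butyldiphenylsilyl)oxy]propyl}-3-methyl-4a,8a-epidioxydecahydroquinoline (1,2-dioxetane, fusion carbons unspecified) | C[C@@H]1CN(CCCO[Si](c2ccccc2)(c2ccccc2)C(C)(C)C)C23CCCCC2(C1)OO3
F2 | step 18 | (E)-1,2-bis(7,8-dimethoxyquinolin-5-yl)ethene | COc1cc(/C=C/c2cc(OC)c(OC)c3ncccc23)c2cccnc2c1OC
F3 | step 10 | (7S)-9-{3-[(tert-butyldiphenylsilyl)oxy]propyl}-7-methyl-1,4-dithia-9-azaspiro[4.9]tetradecan-10-one | C[C@H]1CC2(SCCS2)CCCCC(=O)N(CCCO[Si](c2ccccc2)(c2ccccc2)C(C)(C)C)C1
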